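The synthesis treats ring A as an anisole. O3 lies para to C10, so rings A and B map onto 6-methoxy-1-tetralone with C9 as the ketone carbon, and the angular methyl must be added to a former arene carbon. C8 and C9 are set on the tetralin, and Birch reduction then leaves the C5=C10 alkene. In the key step the β-CH2OH on C9, next to C10, steers a zinc carbenoid onto the β face. This forms C10–C19 and C5–C19, closing one ring and setting both ring-fusion centres at once. The precursor is the C5=C10 octalin 3-ketal with a free C11 hydroxyl and a silyl-masked 8α-oxygen. Acid later breaks C5–C19 to give the 10β-methyl enone.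

Key step: step 8

Numbering and abbreviations: decalin carbons are C1–C10, C11 is on C9, C19 is the carbon that becomes the C10 methyl, and TBS = tert-butyldimethylsilyl.
Assumption: the (+)-(camphorylsulfonyl)oxaziridine is taken to oxidise the enolate face that gives the (R)-carbinol, the sense known for 2-methyl-1-tetralone. Its commercial antipode serves if the sense proves opposite.

Step 1
Reactants: 1 6-methoxy-1-tetralone
Product: 3 rac-6-methoxy-2-methyl-1-tetralone, via lithium enolate 2 (not isolated)
Conditions: LiN(i-Pr)2, THF, −78 °C; MeI, −78 to 0 °C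
Reagents that add atoms: iodomethane, CI
Why: Kinetic deprotonation at the only enolisable position and SN2 methylation (ketone enolate alkylation) should give the monomethyl ketone, whose racemic C8 centre is erased again by enolisation in step 2.

Step 2
Reactants: 3 rac-6-methoxy-2-methyl-1-tetralone
Product: 5 (R)-2-hydroxy-6-methoxy-2-methyl-1-tetralone, via sodium enolate 4 (not isolated)
Conditions: NaN(SiMe3)2, THF, −78 °C; (+)-(camphorylsulfonyl)oxaziridine, −78 °C
Reagents that add atoms: (+)-(camphorylsulfonyl)oxaziridine, CC1(C)[C@@H]2CC[C@]13CS(=O)(=O)N4O[C@@]34C2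
Why: In this Davis asymmetric enolate hydroxylation the ring fixes a single enolate geometry and the camphor-derived reagent hands its oxygen to one enantiotopic face, which sets C8 as R (8α-oxygen, 8β-methyl).

Step 3
Reactants: 5 (R)-2-hydroxy-6-methoxy-2-methyl-1-tetralone
Product: 6 (R)-2-(TBS-oxy)-6-methoxy-2-methyl-1-tetralone
Conditions: TBSOTf, 2,6-lutidine, CH2Cl2, 0 °C to rt
Reagents that add atoms: tert-butyldimethylsilyl triflate, CC(C)(C)[Si](C)(C)OS(=O)(=O)C(F)(F)F
Why: Silyl triflate silylation copes with the tertiary alcohol (the ketone cannot enolise), and a bulky silyl ether is chosen over an acetal-type ether because its oxygen binds zinc poorly and resists acid, which matters in steps 8 and 9.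

Step 4
Reactants: 6 (R)-2-(TBS-oxy)-6-methoxy-2-methyl-1-tetralone
Product: 7 (R)-2-(TBS-oxy)-6-methoxy-2-methyl-1-methylenetetralin
Conditions: Ph3PCH3Br, KOt-Bu, THF, 0 °C to reflux
Reagents that add atoms: methyltriphenylphosphonium bromide, C[P+](c1ccccc1)(c1ccccc1)c1ccccc1.[Br-]
Why: In this Wittig methylenation the hindered aryl ketone has no α-hydrogen on either side, so it can be driven thermally without enolisation or loss of the C8 configuration.

Step 5
Reactants: 7 (R)-2-(TBS-oxy)-6-methoxy-2-methyl-1-methylenetetralin
Product: 9 [(1S,2R)-2-(TBS-oxy)-6-methoxy-2-methyltetralin-1-yl]methanol (8α-OTBS; 9β-CH2OH), via B-alkyl-9-borabicyclononane 8 (not isolated)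
Conditions: 9-borabicyclo[3.3.1]nonane, THF, 65 °C; NaOH, 30% H2O2, 0 °C to rt
Reagents that add atoms: hydrogen peroxide, OO
Why: In this anti-Markovnikov hydroboration–oxidation boron goes to terminal C11 and hydrogen should reach C9 from the α face through the staggered transition state with the donor C8–CH3 bond anti to the borane and the C8–O bond inside (the sense known for uncatalysed dialkylborane additions to 2-substituted allylic ethers), so C11 ends β and trans to the C8 oxygen, and the oxidation retains configuration.

Step 6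
Reactants: 9 [(1S,2R)-2-(TBS-oxy)-6-methoxy-2-methyltetralin-1-yl]methanol
Product: 10 3-methoxy-2,5(10)-diene (1,4-dihydroanisole; 8α-OTBS; 9β-CH2OH)
Conditions: Li, NH3(l), THF, t-BuOH, −78 to −33 °C
Reagents that add atoms: none
Why: Birch reduction protonates C1 and C4 and leaves the donor-bearing C2=C3 enol ether and the tetrasubstituted C5=C10 alkene, while the silyl ether and the alkoxide are inert and no benzylic C–O bond is present to be cleaved.

Step 7
Reactants: 10 3-methoxy-2,5(10)-diene
Product: 11 C5=C10 octalin 3-ethylene ketal (8α-OTBS; 8β-methyl; 9β-CH2OH free)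
Conditions: ethylene glycol, pyridinium p-toluenesulfonate (cat.), CH2Cl2, rt
Reagents that add atoms: ethylene glycol, OCCO
Why: Acid-catalysed addition of the diol to the enol ether followed by transketalisation, under acidity as low as that used for tetrahydropyranyl ether formation, should mask C3 without moving C5=C10 into conjugation and remove the one alkene that would outrun it toward a carbenoid.

Step 8
Reactants: 11 C5=C10 octalin 3-ethylene ketal
Product: 13 5β,10β-methano decalin 3-ethylene ketal (8α-OTBS; 9β-CH2OH), via iodomethylzinc alkoxide 12 (not isolated)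
Conditions: Et2Zn (added first), then CH2I2, CH2Cl2, −15 °C to rt
Reagents that add atoms: diiodomethane, ICI
Why: Et2Zn deprotonates the C11 hydroxyl and exchange with CH2I2 gives the iodomethylzinc alkoxide 12 (aggregated with excess carbenoid), which passes CH2 to C5=C10 through the concerted butterfly transition state of the Simmons–Smith reaction in its Furukawa variant. The closest known case is the hydroxyl-directed cyclopropanation of homoallylic alcohols, in particular of the 5(10)-alkenes obtained by Birch reduction in the 19-nor steroid series. The three-membered ring closes by a suprafacial [2+1] addition in which C10–C19 and C5–C19 form together, so the two new centres are necessarily cis to each other. Their sense (C19 β at C5 and at C10) is controlled by C9, because allylic strain against C1H2 holds the C9–CH2O–Zn arm pseudoaxial on the β face directly above the alkene. The step needs facial selectivity and chemoselectivity: the then axial 8α-silyl ether does not bind zinc and screens the α face, and the only competing π bond (C2=C3) has already become the ketal.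

Step 9
Reactants: 13 5β,10β-methano decalin 3-ethylene ketal
Product: 15 10β-methyl-Δ4-3-octalone (8α-OTBS; 9β-CH2OH), via cyclopropyl ketone 14 (not isolated)
Conditions: 2 M aq HCl, THF, 50 °C
Reagents that add atoms: water, O
Why: Ketal hydrolysis is followed by acid-catalysed isomerisation of the β,γ-cyclopropyl ketone (the homologue of β,γ- to α,β-enone isomerisation, known for 5,10-methano 19-nor steroids), in which the C3=C4 enol pushes toward C5 while C19 is protonated, so the strained C5–C19 bond breaks, C19 remains on C10 as the β-methyl, and the hindered, weakly basic silyl ether keeps C8 from ionising.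

Step 10
Reactants: 15 10β-methyl-Δ4-3-octalone
Product: 16 10β-methyl-Δ4-3-octalone bis-TBS ether (8α-OTBS; 9β-CH2OTBS)
Conditions: TBSCl, imidazole, DMF, rt
Reagents that add atoms: tert-butyldimethylsilyl chloride, CC(C)(C)[Si](C)(C)Cl
Why: Imidazole-promoted silylation of the primary alcohol is needed because a free C11 alkoxide would be O-methylated in step 12.

Step 11
Reactants: 16 10β-methyl-Δ4-3-octalone bis-TBS ether
Product: 17 4-(phenylthiomethyl)-10β-methyl-Δ4-3-octalone bis-TBS ether
Conditions: PhSH, 37% aq CH2O, Et3N, EtOH, reflux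
Reagents that add atoms: formaldehyde, C=O; thiophenol, Sc1ccccc1
Why: In the Kirk–Petrow thiomethylation, established for 10-methyl-Δ4-3-octalones, the α-carbon C4 of the enone adds to formaldehyde and thiophenol traps the resulting 4-methylene ketone, which installs the first C4 carbon without touching C2 or C6.

Step 12
Reactants: 17 4-(phenylthiomethyl)-10β-methyl-Δ4-3-octalone bis-TBS ether
Product: 19 4,4,10β-trimethyl-trans-decal-3-one bis-TBS ether (5α-H), via lithium enolate 18 (not isolated)
Conditions: Li, NH3(l), THF, t-BuOH (2 equiv), −78 to −33 °C; MeI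
Reagents that add atoms: iodomethane, CI
Why: In this dissolving-metal reductive alkylation of an enone, lithium cleaves the C–S bond and reduces the enone, axial protonation of the C5 carbanion opposite the 10β-methyl gives the trans ring fusion (5α-H), and the regiodefined C3–C4 enolate is methylated at C4 to complete the gem-dimethyl group, which avoids hydrogenating a hindered C5=C6 alkene.

Step 13
Reactants: 19 4,4,10β-trimethyl-trans-decal-3-one bis-TBS ether
Product: 20 3α-alcohol (3R; axial OH)
Conditions: LiBH(s-Bu)3, THF, −78 to 0 °C; NaOH, H2O2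
Reagents that add atoms: none
Why: In this bulky trialkylborohydride reduction of a ketone the reagent avoids the axial path past the 1α and 5α hydrogens and attacks equatorially, which should give the axial 3α-alcohol as known for 4,4-dimethyl-3-oxo trans-decalins.

Step 14
Reactants: 20 3α-alcohol; 21 angelic acid
Product: 23 3α-angelate bis-TBS ether, via mixed anhydride 22 (not isolated)
Conditions: 21, 2,4,6-trichlorobenzoyl chloride, Et3N, toluene, rt; then 20, toluene, 80 °C
Reagents that add atoms: none
Why: Yamaguchi-type mixed-anhydride esterification run without a nucleophilic catalyst is the established way to acylate hindered alcohols with angelic acid without Z to E isomerisation, and C3 keeps its configuration because only the O–H bond reacts.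

Step 15
Reactants: 23 3α-angelate bis-TBS ether
Product: 24 3α-angeloyloxy-8α,11-diol
Conditions: 48% aq HF, MeCN, 0 °C to rt
Reagents that add atoms: none
Why: Fluoride-driven cleavage of both silyl ethers (Si–F bond formation) takes place in a weakly acidic medium that should leave the ester, its Z geometry and the tertiary alcohol untouched.

Step 16
Reactants: 24 3α-angeloyloxy-8α,11-diol; 25 umbelliferone
Product: 26 target CNP0189964.4
Conditions: PPh3, diisopropyl azodicarboxylate, THF, 0 to 45 °C
Reagents that add atoms: none
Why: In the Mitsunobu etherification only the primary C11 hydroxyl gives a displaceable alkoxyphosphonium ion, the acidic phenol is the sole competent nucleophile, the tertiary C8 alcohol is inert and no stereocentre is touched.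

Compound list
1 | 6-methoxy-1-tetralone | COc1ccc2c(c1)CCCC2=O | starting material
2 | lithium enolate of 1 | COc1ccc2c(c1)CCC=C2[O-].[Li+] | intermediate
3 | rac-6-methoxy-2-methyl-1-tetralone | COc1ccc2c(c1)CCC(C)C2=O | intermediate
4 | sodium enolate of 3 | COc1ccc2c(c1)CCC(C)=C2[O-].[Na+] | intermediate
5 | (R)-2-hydroxy-6-methoxy-2-methyl-1-tetralone | COc1ccc2c(c1)CC[C@@](C)(O)C2=O | intermediate
6 | (R)-2-(TBS-oxy)-6-methoxy-2-methyl-1-tetralone | COc1ccc2c(c1)CC[C@@](C)(O[Si](C)(C)C(C)(C)C)C2=O | intermediate
7 | (R)-2-(TBS-oxy)-6-methoxy-2-methyl-1-methylenetetralin | COc1ccc2c(c1)CC[C@@](C)(O[Si](C)(C)C(C)(C)C)C2=C | intermediate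
8 | B-(C11-alkyl)-9-borabicyclo[3.3.1]nonane adduct of 7 | COc1ccc2c(c1)CC[C@@](C)(O[Si](C)(C)C(C)(C)C)[C@@H]2CB1C2CCCC1CCC2 | intermediate
9 | [(1S,2R)-2-(TBS-oxy)-6-methoxy-2-methyl-1,2,3,4-tetrahydronaphthalen-1-yl]methanol | COc1ccc2c(c1)CC[C@@](C)(O[Si](C)(C)C(C)(C)C)[C@@H]2CO | intermediate
10 | [(1S,2R)-2-(TBS-oxy)-6-methoxy-2-methyl-1,2,3,4,5,8-hexahydronaphthalen-1-yl]methanol (3-methoxy-2,5(10)-diene) | COC1=CCC2=C(C1)CC[C@@](C)(O[Si](C)(C)C(C)(C)C)[C@@H]2CO | intermediate
11 | C5=C10 octalin 3-ethylene ketal, 8α-OTBS, 8β-methyl, 9β-CH2OH (key-step precursor) | O1CCOC12CCC3=C(C2)CC[C@@](C)(O[Si](C)(C)C(C)(C)C)[C@@H]3CO | intermediate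
12 | iodomethylzinc alkoxide of 11 | O1CCOC12CCC3=C(C2)CC[C@@](C)(O[Si](C)(C)C(C)(C)C)[C@@H]3CO[Zn]CI | intermediate
13 | 5β,10β-methano decalin 3-ethylene ketal, 8α-OTBS, 9β-CH2OH (key-step product) | O1CCOC12CC[C@@]34C[C@]3(C2)CC[C@@](C)(O[Si](C)(C)C(C)(C)C)[C@@H]4CO | intermediate
14 | 5β,10β-methano decal-3-one, 8α-OTBS, 9β-CH2OH | O=C1CC[C@@]23C[C@]2(C1)CC[C@@](C)(O[Si](C)(C)C(C)(C)C)[C@@H]3CO | intermediate
15 | 10β-methyl-Δ4-3-octalone, 8α-OTBS, 8β-methyl, 9β-CH2OH | O=C1CC[C@@]2(C)C(=C1)CC[C@@](C)(O[Si](C)(C)C(C)(C)C)[C@@H]2CO | intermediate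
16 | 10β-methyl-Δ4-3-octalone, 8α-OTBS, 9β-CH2OTBS | O=C1CC[C@@]2(C)C(=C1)CC[C@@](C)(O[Si](C)(C)C(C)(C)C)[C@@H]2CO[Si](C)(C)C(C)(C)C | intermediate
17 | 4-(phenylthiomethyl) derivative of 16 | O=C1CC[C@@]2(C)C(=C1CSc1ccccc1)CC[C@@](C)(O[Si](C)(C)C(C)(C)C)[C@@H]2CO[Si](C)(C)C(C)(C)C | intermediate
18 | lithium C3–C4 enolate, 4-methyl, 5α-H, trans-decalin | [Li+].[O-]C1=C(C)[C@@H]2CC[C@@](C)(O[Si](C)(C)C(C)(C)C)[C@H](CO[Si](C)(C)C(C)(C)C)[C@@]2(C)CC1 | intermediate
19 | 4,4,10β-trimethyl-trans-decal-3-one, 5α-H, 8α-OTBS, 9β-CH2OTBS | O=C1CC[C@]2(C)[C@@H](CO[Si](C)(C)C(C)(C)C)[C@](C)(O[Si](C)(C)C(C)(C)C)CC[C@H]2C1(C)C | intermediate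
20 | 3α-alcohol of 19 (3R) | O[C@@H]1CC[C@]2(C)[C@@H](CO[Si](C)(C)C(C)(C)C)[C@](C)(O[Si](C)(C)C(C)(C)C)CC[C@H]2C1(C)C | intermediate
21 | angelic acid, (Z)-2-methylbut-2-enoic acid | C/C=C(/C)C(=O)O | starting material
22 | angelic 2,4,6-trichlorobenzoic anhydride | C/C=C(/C)C(=O)OC(=O)c1c(Cl)cc(Cl)cc1Cl | intermediate
23 | 3α-angelate of 20 | C/C=C(/C)C(=O)O[C@@H]1CC[C@]2(C)[C@@H](CO[Si](C)(C)C(C)(C)C)[C@](C)(O[Si](C)(C)C(C)(C)C)CC[C@H]2C1(C)C | intermediate
24 | 3α-angeloyloxydrimane-8α,11-diol | C/C=C(/C)C(=O)O[C@@H]1CC[C@]2(C)[C@@H](CO)[C@](C)(O)CC[C@H]2C1(C)C | intermediate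
25 | umbelliferone (7-hydroxycoumarin) | O=c1ccc2ccc(O)cc2o1 | starting material
26 | CNP0189964.4, 3α-angeloyloxy-8α-hydroxydriman-11-yl umbelliferyl ether | C/C=C(/C)C(=O)O[C@@H]1CC[C@]2(C)[C@@H](COc3ccc4ccc(=O)oc4c3)[C@](C)(O)CC[C@H]2C1(C)C | target

Total step count: 16. Longest linear sequence: 16 steps, from 1 to 26; 21 and 25 are bought and enter directly.

Steps most likely to fail

Step 8. Methylene transfer to the tetrasubstituted alkene may be slow. Delivery guided by a single flexible homoallylic alkoxide may then lose facial fidelity while the zinc iodide formed attacks the ketal. The fallback adds a second director inside ring A, the one proven in the 19-nor steroid series. It sets out from 10 and comes back at 14.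
- Oxalic acid in aqueous methanol–THF should hydrolyse the enol ether to the unconjugated β,γ-unsaturated ketone F1.
- NaBH4 in methanol at low temperature, followed by separation of the C3 epimers, should give the 3β-alcohol F2. The 3α epimer is returned to F1 by oxidation.
- Et2Zn–CH2I2 then acts on a substrate with two zinc alkoxides on the β face and no ketal, and should give the 5β,10β-methano diol F3.
- Oxidation selective for the secondary carbinol (NaOCl, AcOH) gives cyclopropyl ketone 14, which is opened as in step 9.

Step 16. Displacement at C11, which is flanked by the quaternary C8 and C10, may be so slow that the alkoxyphosphonium ion is consumed by alkylation of the hydrazide or by elimination. The fallback reverses the polarity and makes the O–aryl bond instead of the C11–O bond. It sets out from 24 and comes back at 26.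
- Diol 24 serves as the nucleophile in a palladium-catalysed C–O cross-coupling with commercial 7-bromocoumarin (O=c1ccc2ccc(Br)cc2o1).
- The conditions are [(allyl)PdCl]2, the biaryl phosphine RockPhos, Cs2CO3, toluene, 90 °C.
- The aryl bromide adds oxidatively to zerovalent palladium and only the primary alkoxide is transferred, so hindrance behind C11 no longer counts and the tertiary alcohol stays out.
- No new isolated compound lies on this path.

Step 5. Facial selectivity of hydrogen delivery to C9 may be poor, because two ring conformers of 7 expose opposite faces of the alkene. The fallback ties the hydride donor to the C8 oxygen. It sets out from 7 and comes back at 9.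
- Bu4NF frees the tertiary allylic alcohol F4.
- 1,1,3,3-Tetramethyldisilazane converts it into the dimethylsilyl ether F5.
- Pt2[(CH2=CHSiMe2)2O]3 triggers intramolecular hydrosilylation to the trans-fused oxasilolane F6.
- The tether can reach C11 only when the C8–O bond lies near the alkene plane. This places the C8 methyl axial on the β face, so hydrogen enters C9 from the α face.
- Tamao–Fleming oxidation (H2O2, KF, KHCO3) gives the trans 8,11-diol F7.
- TBSOTf with 2,6-lutidine gives the bis-silyl ether F8, and camphorsulfonic acid in methanol at 0 °C removes only the primary silyl group to return 9.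

Further compounds
F1 | step 8 | 5(10)-octalin-3-one, 8α-OTBS, 9β-CH2OH | O=C1CCC2=C(C1)CC[C@@](C)(O[Si](C)(C)C(C)(C)C)[C@@H]2CO
F2 | step 8 | 5(10)-octalin-3β-ol, 8α-OTBS, 9β-CH2OH | O[C@H]1CCC2=C(C1)CC[C@@](C)(O[Si](C)(C)C(C)(C)C)[C@@H]2CO
F3 | step 8 | 5β,10β-methano decalin-3β-ol, 8α-OTBS, 9β-CH2OH | O[C@H]1CC[C@@]23C[C@]2(C1)CC[C@@](C)(O[Si](C)(C)C(C)(C)C)[C@@H]3CO
F0 | step 16 | none | none
F4 | step 5 | (R)-6-methoxy-2-methyl-1-methylenetetralin-2-ol | COc1ccc2c(c1)CC[C@@](C)(O)C2=C
F5 | step 5 | dimethylsilyl ether of F4 | COc1ccc2c(c1)CC[C@@](C)(O[SiH](C)C)C2=C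
F6 | step 5 | trans-fused 2,2-dimethyl-1-oxa-2-silacyclopentane spanning O8 and C11 | COc1ccc2c(c1)CC[C@@]3(C)O[Si](C)(C)C[C@H]23
F7 | step 5 | (1S,2R)-1-(hydroxymethyl)-6-methoxy-2-methyltetralin-2-ol | COc1ccc2c(c1)CC[C@@](C)(O)[C@@H]2CO
F8 | step 5 | bis-TBS ether of F7 | COc1ccc2c(c1)CC[C@@](C)(O[Si](C)(C)C(C)(C)C)[C@@H]2CO[Si](C)(C)C(C)(C)C
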